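**Strategy.** The route rests on disconnecting the C4–C5 bond of ring A. In the target, quaternary C4 (gem-dimethyl) adjoins the ring-fusion carbon C5, and C5 is the δ-carbon of a C9 dienone (C9=O, C8=C7, C6=C5) in ring B. One iron-hydride hydrogen-atom-transfer step turns an isopropenyl group into the tertiary C4 radical, which closes ring A by 1,6-addition, forming C4–C5 and the cis ring fusion under control of quaternary C10. The precursor is enantioenriched (R)-2,6-dimethyl-6-(4-methylpent-4-enyl)cyclohexa-2,4-dienone 11. Singlet oxygen, an oxirane of preset configuration and a radical hydrogenation then complete ring B, the spiro ether and the lactone.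

Key step: step 6

Remarks on the chemistry (assumptions and reading of the structure):
- The target SMILES encodes a cis-fused decalin: H5, the C10 methyl, the C6 acetoxy group, the C8 methyl and the ether oxygen on C9 all lie on one face of ring B (called β below), while C1, C4 and C11 lie on the other (α). CIP descriptors: 5S,6S,8R,9R,10R,13R.
- Bicyclic compounds are named on the labdane skeleton for numbering only; configuration is given by the CIP descriptors and the SMILES.
- 4-[(tert-Butyldimethylsilyl)oxy]butanal 15 is assumed to be purchased.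
- Precursor design: dienone 11 is made last, under non-acidic conditions, and used at once in dilute solution, because 6,6-disubstituted cyclohexa-2,4-dienones dimerise by [4+2] cycloaddition and rearrange to phenols in acid. Both double-bond isomers formed on protonation converge on 13.

Step 1
Reactants: 1 2,6-dimethylcyclohexan-1-one; 2 allyl chloroformate
Product: 3 allyl 2,6-dimethylcyclohex-1-en-1-yl carbonate (racemic)
Conditions: NaN(SiMe3)2, THF, −78 °C; then 2, −78 °C to rt
Reagents that add atoms: none
Why: O-acylation of the sodium enolate (the only enolate possible, since both α-carbons are equivalent) by the chloroformate gives the enol carbonate needed for decarboxylative allylation; no stereocentre of the target is involved.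

Step 2
Reactants: 3 allyl 2,6-dimethylcyclohex-1-en-1-yl carbonate
Product: 4 (2S)-2,6-dimethyl-2-(prop-2-en-1-yl)cyclohexan-1-one (both C6 epimers)
Conditions: Pd2(dba)3 (2.5 mol%), (S)-t-BuPHOX (6 mol%), THF, 25 °C
Reagents that add atoms: none
Why: Decarboxylative asymmetric allylic alkylation (Tsuji–Trost type): loss of CO2 gives a π-allylpalladium enolate, and the (S)-phosphinooxazoline ligand steers C–C bond formation to the enolate face that sets the quaternary carbon (later C10) as S, the sense known for 2-alkylcyclohexanone enol carbonates; the C6 methyl centre is carried as a mixture because step 4 erases it.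

Step 3
Reactants: 4 (2S)-2,6-dimethyl-2-(prop-2-en-1-yl)cyclohexan-1-one; 5 2-bromopropene
Product: 7 (2S)-2,6-dimethyl-2-(4-methylpent-4-en-1-yl)cyclohexan-1-one (both C6 epimers), via alkylborane 6 (not isolated)
Conditions: 9-BBN, THF, 0 °C to rt; then 5, Pd(dppf)Cl2 (5 mol%), K3PO4 (aq), DMF, rt
Reagents that add atoms: none
Why: Anti-Markovnikov hydroboration of the terminal alkene with 9-BBN (much faster than reduction of the hindered ketone) followed by B-alkyl Suzuki–Miyaura coupling with the alkenyl bromide installs the isopropenyl terminus (future C4 with its two methyls) without touching the quaternary centre.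

Step 4
Reactants: 7 (2S)-2,6-dimethyl-2-(4-methylpent-4-en-1-yl)cyclohexan-1-one
Product: 9 (6R)-2,6-dimethyl-6-(4-methylpent-4-en-1-yl)cyclohex-2-en-1-one, via silyl enol ether 8 (not isolated)
Conditions: LiN(iPr)2, THF, −78 to 0 °C; Me3SiCl; then Pd(OAc)2 (1.1 equiv), MeCN, rt
Reagents that add atoms: none
Why: Saegusa–Ito oxidation: the ketone can enolise only towards the methyl-bearing carbon, and palladation of the silyl enol ether with β-hydride elimination into the ring should give the conjugated trisubstituted enone, removing the uncontrolled methyl stereocentre.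

Step 5
Reactants: 9 (6R)-2,6-dimethyl-6-(4-methylpent-4-en-1-yl)cyclohex-2-en-1-one
Product: 11 (6R)-2,6-dimethyl-6-(4-methylpent-4-en-1-yl)cyclohexa-2,4-dien-1-one, via silyl dienol ether 10 (not isolated)
Conditions: LiN(iPr)2, THF, −78 °C; Me3SiCl; then Pd(OAc)2 (1.1 equiv), MeCN, rt, dark; used at once
Reagents that add atoms: none
Why: With no α′ hydrogen the enone is deprotonated at the γ-carbon to the linear dienolate, and Saegusa–Ito oxidation of its silyl ether (palladation at the γ-terminus, β-hydride elimination from the adjacent CH2) should give the 2,4-dienone, which is kept cold, dilute and dark because such dienones dimerise by [4+2] cycloaddition.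

Step 6
Reactants: 11 (6R)-2,6-dimethyl-6-(4-methylpent-4-en-1-yl)cyclohexa-2,4-dien-1-one
Product: 13 (4aS,8aR)-2,5,5,8a-tetramethyl-4a,5,6,7,8,8a-hexahydronaphthalen-1(4H)-one (cis-fused), via deconjugated enone 12 (not isolated)
Conditions: Fe(acac)3 (0.3 equiv), PhSiH3 (2.5 equiv), EtOH/(CH2OH)2 5:1, 0.02 M, rt to 40 °C; then DBU (0.2 equiv), rt
Reagents that add atoms: none
Why: Hydrogen-atom transfer from the iron hydride formed from Fe(acac)3 and PhSiH3 to the CH2 terminus of the electron-rich 1,1-disubstituted alkene gives the nucleophilic tertiary C4 radical, which adds to C5, the δ-terminus of the C9 dienone, forming C4–C5; the oxygen-stabilised pentadienyl radical is then reduced by the divalent iron species to the dienolate and protonated by ethanol, and DBU moves any C6=C7 isomer 12 into conjugation. The closest known reaction type is the iron-hydride-initiated reductive radical conjugate (Giese-type) cyclisation of alkenes onto enones that builds quaternary carbons, of which this is the vinylogous 1,6 mode. Ring A closes in the 6-exo-trig mode, since 7-endo attack at C6 would be slower and give a less stabilised radical. The only new stereocentre, C5, is controlled by quaternary C10: the three-carbon tether can reach C5 only on the face from which it hangs, through a chair-like transition state, so H5 ends cis to the C10 methyl, and C5, not being α to the carbonyl, cannot epimerise afterwards. The step needs chemoselective hydrogen-atom transfer to the isopropenyl group over the electron-poor dienone, which the polarity match of the hydride with the electron-rich alkene should secure, and it needs high dilution at mild temperature to outrun dimerisation of the dienone.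

Step 7
Reactants: 13 (4aS,8aR)-2,5,5,8a-tetramethyl-4a,5,6,7,8,8a-hexahydronaphthalen-1(4H)-one
Product: 14 (4aS,8aR)-2,5,5,8a-tetramethyl-4a,5,6,7,8,8a-hexahydronaphthalen-1-yl trifluoromethanesulfonate
Conditions: KN(SiMe3)2, THF, −78 °C; PhNTf2, −78 to 0 °C
Reagents that add atoms: N-phenylbis(trifluoromethanesulfonimide), O=S(=O)(N(c1ccccc1)S(=O)(=O)C(F)(F)F)C(F)(F)F
Why: C10 is quaternary, so the amide base can only remove a γ-proton at C6, and O-sulfonylation of the extended potassium dienolate gives the C6=C7–C8=C9 dienyl triflate without affecting C5 or C10.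

Step 8
Reactants: 15 4-[(tert-butyldimethylsilyl)oxy]butanal
Product: 16 4-[(tert-butyldimethylsilyl)oxy]-2-methylidenebutanal
Conditions: CH2O (37% aq), pyrrolidine (10 mol%), EtCO2H (10 mol%), i-PrOH, 45 °C
Reagents that add atoms: formaldehyde, C=O
Why: Amine-catalysed Mannich condensation of the enolisable aldehyde with formaldehyde followed by elimination (α-methylenation) gives the 2-substituted acrolein; the silyl ether tolerates the buffered conditions.

Step 9
Reactants: 16 4-[(tert-butyldimethylsilyl)oxy]-2-methylidenebutanal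
Product: 17 2-{2-[(tert-butyldimethylsilyl)oxy]ethyl}prop-2-en-1-ol
Conditions: NaBH4, CeCl3·7H2O, MeOH, 0 °C
Reagents that add atoms: none
Why: Luche reduction delivers hydride 1,2 to the enal and gives the 2-substituted allylic alcohol needed for directed epoxidation.

Step 10
Reactants: 17 2-{2-[(tert-butyldimethylsilyl)oxy]ethyl}prop-2-en-1-ol
Product: 18 [(2R)-2-{2-[(tert-butyldimethylsilyl)oxy]ethyl}oxiran-2-yl]methanol
Conditions: Ti(OiPr)4 (10 mol%), D-(−)-diethyl tartrate (12 mol%), t-BuOOH, 4 Å molecular sieves, CH2Cl2, −20 °C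
Reagents that add atoms: tert-butyl hydroperoxide, CC(C)(C)OO
Why: Sharpless asymmetric epoxidation: the allylic hydroxyl binds the titanium tartrate catalyst and the D-tartrate ligand directs oxygen transfer to the alkene face that gives the R epoxy alcohol (L-tartrate is known to give S-2-alkylglycidols), which fixes the future C13.

Step 11
Reactants: 18 [(2R)-2-{2-[(tert-butyldimethylsilyl)oxy]ethyl}oxiran-2-yl]methanol
Product: 19 (2S)-2-{2-[(tert-butyldimethylsilyl)oxy]ethyl}oxirane-2-carbaldehyde
Conditions: TEMPO (10 mol%), PhI(OAc)2, CH2Cl2, rt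
Reagents that add atoms: none
Why: Oxoammonium (TEMPO) oxidation stops at the aldehyde under non-aqueous, nearly neutral conditions, and the fully substituted oxirane carbon cannot epimerise (the descriptor changes only through CIP priorities).

Step 12
Reactants: 19 (2S)-2-{2-[(tert-butyldimethylsilyl)oxy]ethyl}oxirane-2-carbaldehyde
Product: 20 (2R)-2-{2-[(tert-butyldimethylsilyl)oxy]ethyl}-2-ethenyloxirane
Conditions: Ph3PCH3Br, KOtBu, THF, 0 °C
Reagents that add atoms: methyltriphenylphosphonium bromide, C[P+](c1ccccc1)(c1ccccc1)c1ccccc1.[Br-]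
Why: Wittig methylenation of the non-enolisable aldehyde adds C11 as a terminal vinyl group for hydroboration and leaves the oxirane untouched.

Step 13
Reactants: 20 (2R)-2-{2-[(tert-butyldimethylsilyl)oxy]ethyl}-2-ethenyloxirane; 14 (4aS,8aR)-2,5,5,8a-tetramethyl-4a,5,6,7,8,8a-hexahydronaphthalen-1-yl trifluoromethanesulfonate
Product: 22 (5S,10R,13S)-15-[(tert-butyldimethylsilyl)oxy]-13,16-epoxylabda-6,8-diene, via alkylborane 21 (not isolated)
Conditions: 9-BBN, THF, 0 °C to rt; then 14, Pd(dppf)Cl2 (10 mol%), AsPh3, Cs2CO3, DMF/THF/H2O, rt to 50 °C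
Reagents that add atoms: none
Why: Hydroboration of the vinyl group with bulky 9-BBN puts boron on C11, and B-alkyl Suzuki–Miyaura coupling with the alkenyl triflate (dppf ligand to suppress β-hydride elimination) forms C9–C11 without involving any stereocentre.

Step 14
Reactants: 22 (5S,10R,13S)-15-[(tert-butyldimethylsilyl)oxy]-13,16-epoxylabda-6,8-diene
Product: 24 (5S,6S,9R,10R,13S)-15-[(tert-butyldimethylsilyl)oxy]-13,16-epoxylabd-7-ene-6,9-diol, via endoperoxide 23 (not isolated)
Conditions: O2, tetraphenylporphyrin (cat.), visible light, CH2Cl2, −78 °C; then thiourea, MeOH, 0 °C to rt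
Reagents that add atoms: dioxygen, O=O
Why: Singlet oxygen adds to the cisoid ring B diene in a [4+2] cycloaddition from the β face, which carries only H5 and the C10 methyl whereas the α face is blocked by C1 and the C4 gem-dimethyl group of the folded cis-decalin, so O6 and O9 arrive cis to each other and β; thiourea then reduces the O–O bond to the cis-ene-diol without touching the oxirane.

Step 15
Reactants: 24 (5S,6S,9R,10R,13S)-15-[(tert-butyldimethylsilyl)oxy]-13,16-epoxylabd-7-ene-6,9-diol (crude)
Product: 25 (5S,6S,9R,10R,13S)-15-[(tert-butyldimethylsilyl)oxy]-13,16-epoxy-9-hydroxylabd-7-en-6-yl acetate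
Conditions: Ac2O, pyridine, DMAP (cat.), CH2Cl2, 0 °C
Reagents that add atoms: acetic anhydride, CC(=O)OC(C)=O
Why: DMAP-catalysed acylation discriminates the secondary C6 hydroxyl from the tertiary C9 hydroxyl and installs the acetate of the target with retention at C6.

Step 16
Reactants: 25 (5S,6S,9R,10R,13S)-15-[(tert-butyldimethylsilyl)oxy]-13,16-epoxy-9-hydroxylabd-7-en-6-yl acetate
Product: 26 (5S,6S,9R,10R,13R)-15-[(tert-butyldimethylsilyl)oxy]-9,13-epoxy-16-hydroxylabd-7-en-6-yl acetate
Conditions: camphorsulfonic acid (10 mol%), CH2Cl2, 0 °C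
Reagents that add atoms: none
Why: Acid-catalysed intramolecular epoxide opening: the tertiary C9 hydroxyl attacks the more substituted oxirane carbon C13 in the 5-exo mode with inversion, so the preset oxirane configuration is translated into the R spiro centre C13 and C16 is released as a primary alcohol.

Step 17
Reactants: 26 (5S,6S,9R,10R,13R)-15-[(tert-butyldimethylsilyl)oxy]-9,13-epoxy-16-hydroxylabd-7-en-6-yl acetate
Product: 29 (5S,6S,9R,10R,13R)-6-acetoxy-9,13-epoxylabd-7-en-16,15-olide, via silyloxy acid 27 (not isolated), via hydroxy acid 28 (not isolated)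
Conditions: TEMPO (20 mol%), PhI(OAc)2 (2.2 equiv), MeCN/H2O, rt; then HF (48% aq), rt
Reagents that add atoms: water, O
Why: TEMPO/PhI(OAc)2 in aqueous acetonitrile oxidises the neopentyl-type primary alcohol through the aldehyde hydrate to the acid without affecting acetate, silyl ether or alkene, and aqueous HF then cleaves the silyl ether so that the γ-hydroxy acid lactonises to the five-membered lactone (C16 carbonyl, C15–O).

Step 18
Reactants: 29 (5S,6S,9R,10R,13R)-6-acetoxy-9,13-epoxylabd-7-en-16,15-olide
Product: 30 (5S,6S,8R,9R,10R,13R)-6-acetoxy-9,13-epoxylabdan-16,15-olide (CNP0081177.1)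
Conditions: Mn(dpm)3 (10 mol%), PhSiH3, t-BuOOH, i-PrOH, rt
Reagents that add atoms: none
Why: Metal-hydride hydrogen-atom-transfer hydrogenation: a hydrogen atom is delivered to C7 and the tertiary C8 radical should then be quenched under product-stability control, axially on the α face anti to the axial C9–O bond, which places the C8 methyl equatorial and β (the epimer would suffer a 1,3-diaxial clash with C1), whereas surface hydrogenation would be expected to add from the open β face.

**Compound list**

1 | 2,6-dimethylcyclohexan-1-one (cis/trans mixture) | CC1CCCC(C)C1=O | starting material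
2 | allyl chloroformate | C=CCOC(Cl)=O | starting material
3 | allyl 2,6-dimethylcyclohex-1-en-1-yl carbonate (racemic) | C=CCOC(=O)OC1=C(C)CCCC1C | intermediate
4 | (2S)-2,6-dimethyl-2-(prop-2-en-1-yl)cyclohexan-1-one (both C6 epimers) | C=CC[C@]1(C)CCCC(C)C1=O | intermediate
5 | 2-bromopropene | CC(Br)=C | starting material
6 | B-alkyl-9-BBN adduct of 4 (boron on the terminal carbon of the former allyl group; quaternary centre unchanged) | B1(C2CCCC1CCC2)CCC[C@]1(C)CCCC(C)C1=O | intermediate (not isolated)
7 | (2S)-2,6-dimethyl-2-(4-methylpent-4-en-1-yl)cyclohexan-1-one (both C6 epimers) | C=C(C)CCC[C@]1(C)CCCC(C)C1=O | intermediate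
8 | trimethylsilyl enol ether of 7 (tetrasubstituted enol ether on the methyl side; quaternary centre unchanged) | C=C(C)CCC[C@]1(C)CCCC(C)=C1O[Si](C)(C)C | intermediate (not isolated)
9 | (6R)-2,6-dimethyl-6-(4-methylpent-4-en-1-yl)cyclohex-2-en-1-one | C=C(C)CCC[C@]1(C)CCC=C(C)C1=O | intermediate
10 | 2-(trimethylsilyloxy)-1,3-diene from 9 (linear silyl dienol ether; quaternary centre unchanged) | C=C(C)CCC[C@]1(C)CC=CC(C)=C1O[Si](C)(C)C | intermediate (not isolated)
11 | (6R)-2,6-dimethyl-6-(4-methylpent-4-en-1-yl)cyclohexa-2,4-dien-1-one | C=C(C)CCC[C@]1(C)C=CC=C(C)C1=O | intermediate (key-step precursor)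
12 | (4aS,8aR)-2,5,5,8a-tetramethyl-4a,5,6,7,8,8a-hexahydronaphthalen-1(2H)-one (cis-fused; C3=C4 alkene; C2 epimers) | C1=CC(C)C(=O)[C@]2(C)CCCC(C)(C)[C@H]12 | intermediate (not isolated)
13 | (4aS,8aR)-2,5,5,8a-tetramethyl-4a,5,6,7,8,8a-hexahydronaphthalen-1(4H)-one (cis-fused: H4a and the 8a-methyl on the same face) | C1C=C(C)C(=O)[C@]2(C)CCCC(C)(C)[C@H]12 | intermediate (key-step product)
14 | (4aS,8aR)-2,5,5,8a-tetramethyl-4a,5,6,7,8,8a-hexahydronaphthalen-1-yl trifluoromethanesulfonate | C1=CC(C)=C(OS(=O)(=O)C(F)(F)F)[C@]2(C)CCCC(C)(C)[C@H]12 | intermediate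
15 | 4-[(tert-butyldimethylsilyl)oxy]butanal | O=CCCCO[Si](C)(C)C(C)(C)C | starting material
16 | 4-[(tert-butyldimethylsilyl)oxy]-2-methylidenebutanal | O=CC(=C)CCO[Si](C)(C)C(C)(C)C | intermediate
17 | 2-{2-[(tert-butyldimethylsilyl)oxy]ethyl}prop-2-en-1-ol | OCC(=C)CCO[Si](C)(C)C(C)(C)C | intermediate
18 | [(2R)-2-{2-[(tert-butyldimethylsilyl)oxy]ethyl}oxiran-2-yl]methanol | OC[C@]1(CCO[Si](C)(C)C(C)(C)C)CO1 | intermediate
19 | (2S)-2-{2-[(tert-butyldimethylsilyl)oxy]ethyl}oxirane-2-carbaldehyde | O=C[C@]1(CCO[Si](C)(C)C(C)(C)C)CO1 | intermediate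
20 | (2R)-2-{2-[(tert-butyldimethylsilyl)oxy]ethyl}-2-ethenyloxirane | C=C[C@]1(CCO[Si](C)(C)C(C)(C)C)CO1 | intermediate
21 | B-alkyl-9-BBN adduct of 20 (boron on C11; oxirane configuration unchanged) | B1(C2CCCC1CCC2)CC[C@]1(CCO[Si](C)(C)C(C)(C)C)CO1 | intermediate (not isolated)
22 | (5S,10R,13S)-15-[(tert-butyldimethylsilyl)oxy]-13,16-epoxylabda-6,8-diene (A/B cis) | C1=CC(C)=C(CC[C@]3(CCO[Si](C)(C)C(C)(C)C)CO3)[C@]2(C)CCCC(C)(C)[C@H]12 | intermediate
23 | (5S,6S,9R,10R,13S)-15-[(tert-butyldimethylsilyl)oxy]-13,16-epoxy-6,9-epidioxylabd-7-ene (peroxide bridge β) | C1(C)=C[C@@H]2OO[C@@]1(CC[C@]4(CCO[Si](C)(C)C(C)(C)C)CO4)[C@]3(C)CCCC(C)(C)[C@H]23 | intermediate (not isolated)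
24 | (5S,6S,9R,10R,13S)-15-[(tert-butyldimethylsilyl)oxy]-13,16-epoxylabd-7-ene-6,9-diol (both hydroxyls β) | O[C@H]1C=C(C)[C@](O)(CC[C@]3(CCO[Si](C)(C)C(C)(C)C)CO3)[C@]2(C)CCCC(C)(C)[C@H]12 | intermediate
25 | (5S,6S,9R,10R,13S)-15-[(tert-butyldimethylsilyl)oxy]-13,16-epoxy-9-hydroxylabd-7-en-6-yl acetate | CC(=O)O[C@H]1C=C(C)[C@](O)(CC[C@]3(CCO[Si](C)(C)C(C)(C)C)CO3)[C@]2(C)CCCC(C)(C)[C@H]12 | intermediate
26 | (5S,6S,9R,10R,13R)-15-[(tert-butyldimethylsilyl)oxy]-9,13-epoxy-16-hydroxylabd-7-en-6-yl acetate | CC(=O)O[C@H]1C=C(C)[C@]2(CC[C@](CO)(CCO[Si](C)(C)C(C)(C)C)O2)[C@]2(C)CCCC(C)(C)[C@H]12 | intermediate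
27 | (5S,6S,9R,10R,13R)-6-acetoxy-15-[(tert-butyldimethylsilyl)oxy]-9,13-epoxylabd-7-en-16-oic acid | CC(=O)O[C@H]1C=C(C)[C@]2(CC[C@](C(=O)O)(CCO[Si](C)(C)C(C)(C)C)O2)[C@]2(C)CCCC(C)(C)[C@H]12 | intermediate (not isolated)
28 | (5S,6S,9R,10R,13R)-6-acetoxy-9,13-epoxy-15-hydroxylabd-7-en-16-oic acid | CC(=O)O[C@H]1C=C(C)[C@]2(CC[C@](C(=O)O)(CCO)O2)[C@]2(C)CCCC(C)(C)[C@H]12 | intermediate (not isolated)
29 | (5S,6S,9R,10R,13R)-6-acetoxy-9,13-epoxylabd-7-en-16,15-olide | CC(=O)O[C@H]1C=C(C)[C@]2(CC[C@]3(CCOC3=O)O2)[C@]2(C)CCCC(C)(C)[C@H]12 | intermediate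
30 | (5S,6S,8R,9R,10R,13R)-6-acetoxy-9,13-epoxylabdan-16,15-olide (A/B cis; CNP0081177.1) | CC(=O)O[C@H]1C[C@@H](C)[C@]2(CC[C@]3(CCOC3=O)O2)[C@]2(C)CCCC(C)(C)[C@H]12 | target

**Step count.** 18 steps in total. The longest linear sequence is 13 steps (steps 1–7 and 13–18); the oxirane fragment takes steps 8–12.

**Steps most likely to fail, with fallbacks**

1. Step 6 (key step). What may go wrong: hydrogen-atom transfer to, or conjugate reduction of, the dienone instead of the isopropenyl group; quenching of the tertiary radical before it adds to C5; or dimerisation of the dienone. The fallback generates the same radical without a metal hydride and sets out from 11. Markovnikov addition of HBr (HBr in AcOH/CH2Cl2, −20 °C, short contact) to the isopropenyl group should give the tertiary bromide F1. A tin-hydride chain reaction (Bu3SnH, AIBN, slow addition, benzene, 80 °C) then forms the C4 radical by bromine abstraction; with no pendant alkene left, warming is tolerable. The cyclised dienyloxy radical takes hydrogen from the stannane, and DBU as in step 6 brings the material back to 13.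

2. Step 18. What may go wrong: poor facial selectivity in hydrogen delivery to the C8 radical, giving the C8 epimer. The fallback puts C8 under equilibrium control and sets out from 29. Hydroboration–oxidation (BH3·SMe2, THF, 0 °C; NaBO3·4H2O) should give the 7-alcohol F2, and Swern oxidation the 7-ketone F3. In F3, C8 (and C6) are α to the carbonyl and should equilibrate with DBU to the arrangement with the C8 methyl and C6 acetoxy group equatorial and β. Dithiolane formation (ethane-1,2-dithiol, BF3·OEt2) should give the dithiolane F4, and desulfurisation with Ni2B (from NiCl2·6H2O and NaBH4) removes the C7 function and returns to 30.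

3. Step 13. What may go wrong: slow transmetalation of the alkyl borate to the crowded alkenylpalladium centre (flanked by quaternary C10 and the C8 methyl), so that protodeboronation, β-hydride elimination or attack of the aqueous base on the oxirane take over. The fallback is a base-free Negishi coupling and sets out from 21. Iodinolysis (I2, NaOMe, THF/MeOH, 0 °C) should give the primary iodide F5, and zinc insertion (Zn dust, LiCl, THF) the alkylzinc iodide F6. Coupling of F6 with 14 (Pd2(dba)3, SPhos, THF, rt to 50 °C) returns to 22.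

**Further compounds**

F1 | step 6 | (6R)-6-(4-bromo-4-methylpentyl)-2,6-dimethylcyclohexa-2,4-dien-1-one | CC(C)(Br)CCC[C@]1(C)C=CC=C(C)C1=O
F2 | step 18 | 7-hydroxy derivative of 30 from hydroboration of 29 (C7 and C8 not yet fixed) | CC(=O)O[C@H]1C(O)C(C)[C@]2(CC[C@]3(CCOC3=O)O2)[C@]2(C)CCCC(C)(C)[C@H]12
F3 | step 18 | 7-oxo derivative of 30 (C8 methyl equilibrated to β) | CC(=O)O[C@H]1C(=O)[C@@H](C)[C@]2(CC[C@]3(CCOC3=O)O2)[C@]2(C)CCCC(C)(C)[C@H]12
F4 | step 18 | 1,3-dithiolane of F3 at C7 | CC(=O)O[C@H]1C2(SCCS2)[C@@H](C)[C@]2(CC[C@]3(CCOC3=O)O2)[C@]2(C)CCCC(C)(C)[C@H]12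
F5 | step 13 | 2-{2-[(tert-butyldimethylsilyl)oxy]ethyl}-2-(2-iodoethyl)oxirane (oxirane configuration as in 20) | ICC[C@]1(CCO[Si](C)(C)C(C)(C)C)CO1
F6 | step 13 | alkylzinc iodide from F5 (zinc on C11) | I[Zn]CC[C@]1(CCO[Si](C)(C)C(C)(C)C)CO1
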